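**Retrosynthetic overview**

1. The target is methyl (5E,7Z,12R,14Z)-10-bromo-12-hydroxy-9-oxoprosta-5,7,10,14-tetraenoate (prostanoid numbering C1–C20 is used below); its only ring, the cyclopentenone C8–C12, is formed last.
2. Key disconnection, both bonds in one operation: C9–C10 and C8–C12. This is a formal (3+2) annulation of a C8–C9 unit (an α-stannylated 1-alkoxyallene that already carries C1–C7) with a C10–C12 unit (a β,β-dibromo enone that carries C13–C20), by Stille coupling followed by a Lewis-acid 4π closure of iso-Nazarov type.
3. Enabling feature: in the ring, the ketone carbon C9 and its neighbour C8 with the exocyclic C7=C8 bond are the oxygen-bearing and the central carbon of an allenyl ether (a masked α-alkylidene ketone). The carbinol carbon C12, joined to C9 through C10=C11, is a latent ketone that the nucleophilic C8 can reach, and C10–Br is what remains of a CBr2 group after one cross-coupling.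
4. Stereochemistry: the allene axis (set by a chiral propargylic acetal) is transferred to C12 and fixes the 7Z alkene; 5E comes from hydrozirconation and 14Z from (Z)-non-3-en-1-ol.
5. Fragments: the dibromo enone takes 5 steps; the stannylallene takes 6 steps, with a trimethyl orthoester masking the methyl ester against organolithium reagents.

Key step: step 12

Assumption (chemistry): the enantiomer of the acetal in step 9 is chosen so that anti-SN2′ opening forms the (aR)-allenyl ether. The sense of the second chirality transfer is taken as drawn, namely ring closure in step 12 through the Lewis-acid complex with the ketone oxygen outside and C13 inside the U-shaped cation; if that sense is opposite, the (aS)-allenyl ether is made instead and nothing else changes.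

Notation: an allene axis is written in SMILES with [C@] or [C@@] on the central allene carbon and explicit hydrogens on the terminal allene carbons.

**Route**

Step 1
Reactants: 1 (Z)-non-3-en-1-ol
Product: 2 (Z)-non-3-enal
Conditions: Dess–Martin periodinane, NaHCO3, CH2Cl2, 0 °C → rt; used without chromatography
Reagents that add atoms: none
Why: Dess–Martin oxidation under bicarbonate buffer should give the β,γ-unsaturated aldehyde without moving the skipped Z alkene into conjugation.

Step 2
Reactants: 2 (Z)-non-3-enal; 3 ethynylmagnesium bromide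
Product: 4 (5Z)-undec-5-en-1-yn-3-ol (racemic)
Conditions: THF, −78 → −20 °C; then H2O
Reagents that add atoms: none
Why: Grignard 1,2-addition at low temperature should outrun enolisation of the aldehyde; the carbinol centre is racemic and is removed in step 4.

Step 3
Reactants: 4 (5Z)-undec-5-en-1-yn-3-ol
Product: 5 (5Z)-1-bromoundec-5-en-1-yn-3-ol (racemic)
Conditions: N-bromosuccinimide, AgNO3 (10 mol%), acetone, rt, dark
Reagents that add atoms: N-bromosuccinimide, O=C1CCC(=O)N1Br
Why: silver-catalysed electrophilic bromination of a terminal alkyne (via the silver acetylide) should leave the Z alkene and the alcohol untouched.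

Step 4
Reactants: 5 (5Z)-1-bromoundec-5-en-1-yn-3-ol
Product: 6 (5Z)-1-bromoundec-5-en-1-yn-3-one
Conditions: Dess–Martin periodinane, NaHCO3, CH2Cl2, 0 °C
Reagents that add atoms: none
Why: Dess–Martin oxidation of the propargylic alcohol under neutral conditions should give the bromo ynone without enolising the doubly activated C13 methylene.

Step 5
Reactants: 6 (5Z)-1-bromoundec-5-en-1-yn-3-one
Product: 7 (5Z)-1,1-dibromoundeca-1,5-dien-3-one
Conditions: LiBr, AcOH, MeCN, rt
Reagents that add atoms: lithium bromide, [Li+].[Br-]
Why: conjugate hydrobromination of the ynone (bromide adds to the bromine-bearing β carbon, the proton to the α carbon) should give the gem-dibromo enone, and the weakly acidic medium should not isomerise the skipped alkene.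

Step 6
Reactants: 8 4-bromo-1,1,1-trimethoxybutane; 9 lithium acetylide–ethylenediamine complex
Product: 10 6,6,6-trimethoxyhex-1-yne
Conditions: DMSO, 15 °C → rt
Reagents that add atoms: none
Why: SN2 alkylation of lithium acetylide by a primary bromide; the orthoester is inert to base and masks the future C1 ester.

Step 7
Reactants: 10 6,6,6-trimethoxyhex-1-yne
Product: 12 (1E)-1-iodo-6,6,6-trimethoxyhex-1-ene, via alkenylzirconocene chloride 11 (not isolated)
Conditions: Cp2Zr(H)Cl, THF, rt; then I2, 0 °C; aq. Na2S2O3/NaHCO3 work-up
Reagents that add atoms: iodine, II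
Why: syn hydrozirconation places zirconium on the terminal carbon and iodinolysis proceeds with retention, which sets the future 5E alkene.

Step 8
Reactants: 13 3,3-diethoxyprop-1-yne; 14 threo-butane-2,3-diol (the enantiomer needed for step 9)
Product: 15 2-ethynyl-trans-4,5-dimethyl-1,3-dioxolane
Conditions: p-TsOH·H2O (1 mol%), toluene, 90 °C, ethanol distilled off
Reagents that add atoms: none
Why: acid-catalysed transacetalisation driven by removal of ethanol; the two stereocentres come unchanged from the diol.

Step 9
Reactants: 12 (1E)-1-iodo-6,6,6-trimethoxyhex-1-ene; 15 2-ethynyl-trans-4,5-dimethyl-1,3-dioxolane (enantiomer giving the drawn allene axis)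
Product: 18 threo-3-{[(aR,4E)-9,9,9-trimethoxynona-1,2,4-trien-1-yl]oxy}butan-2-ol, via alkenyllithium 16 (not isolated), via alkenylcopper 17 (not isolated)
Conditions: t-BuLi (2.0 equiv), Et2O, −78 °C; CuBr·SMe2 (1.0 equiv), MgBr2·OEt2 (1.2 equiv), −40 °C; then 15, −40 → −10 °C; then H2O; chromatography on Et3N-deactivated silica
Reagents that add atoms: none
Why: copper-mediated SN2′ opening of a propargylic acetal (syn carbocupration with the alkenyl group going to the alkyne terminus, then magnesium-assisted anti β-elimination of one acetal oxygen) is the known route to alkoxyallenes, and in the threo-diol acetal the two C–O bonds are diastereotopic, so the auxiliary sets the allene axis while the E alkene survives iodine–lithium exchange with retention.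

Step 10
Reactants: 18 threo-3-{[(aR,4E)-9,9,9-trimethoxynona-1,2,4-trien-1-yl]oxy}butan-2-ol
Product: 19 tert-butyl(dimethyl){[threo-3-{[(aR,4E)-9,9,9-trimethoxynona-1,2,4-trien-1-yl]oxy}butan-2-yl]oxy}silane
Conditions: TBSCl, imidazole, DMF, 0 °C → rt
Reagents that add atoms: tert-butyldimethylsilyl chloride, CC(C)(C)[Si](C)(C)Cl
Why: silylation of the secondary alcohol, so that it tolerates n-BuLi and cannot trap the C9 oxocarbenium ion of step 12 as a cyclic ketal.

Step 11
Reactants: 19 (the silyl ether above)
Product: 21 tributyl[(aS,4E)-1-{[threo-3-{[tert-butyl(dimethyl)silyl]oxy}butan-2-yl]oxy}-9,9,9-trimethoxynona-1,2,4-trien-1-yl]stannane, via lithioallene 20 (not isolated)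
Conditions: n-BuLi, THF, −78 °C, 30 min; Bu3SnCl, −78 → −40 °C; chromatography on Et3N-deactivated silica
Reagents that add atoms: tributyltin chloride, CCCC[Sn](Cl)(CCCC)CCCC
Why: oxygen-directed α-lithiation of the allenyl ether at C9 (kinetically preferred over the C7–H) and stannylation should both retain the allene axis; the descriptor becomes aS only because tin outranks oxygen.

Step 12
Reactants: 7 (5Z)-1,1-dibromoundeca-1,5-dien-3-one; 21 (the stannane above)
Product: 25 methyl (5E,7Z,12R,14Z)-10-bromo-12-hydroxy-9-oxoprosta-5,7,10,14-tetraenoate (target), via trans-trienone 22 (not isolated), via cis-trienone 23 (not isolated), via oxocarbenium bromide 24 (not isolated)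
Conditions: Pd2(dba)3 (2.5 mol%), P(2-furyl)3 (10 mol%), toluene, 45 °C, 1.0 equiv of 21; then CH2Cl2, MgBr2·OEt2 (3 equiv), −40 → 0 °C; then pH 4 citrate buffer, THF, 0 °C
Reagents that add atoms: water, O
Why: Proposed new method: Stille coupling at the less hindered C–Br bond of 7 (trans to the acyl group) should join C9 to C10 with retention of the allene axis and leave the second bromine on C10, after which MgBr2 equilibrates the C10=C11 geometry (bromide addition–elimination at the β-bromo enone) and activates the C12 ketone, so that the cis isomer 23 becomes an O-metalated 1-oxypentadienyl cation spanning C12–C11–C10–C9–C8 that closes between C8 and C12. The closest known reaction types are the Stille coupling of α-alkoxyvinylstannanes with gem-dibromoalkenes, the allene ether Nazarov cyclisation and the iso-Nazarov cyclisation of 2,4-dienals, of which this step is the hybrid; it can equally be read as an intramolecular Mukaiyama-type aldol addition of an enol ether to a ketone. The cyclopentenone ring closes by a thermally allowed conrotatory 4π electrocyclisation (formally 5-(enolendo)-exo-trig); the resulting C9 oxocarbenium ion 24 is hydrolysed to the ketone on work-up, which also turns the orthoester into the methyl ester. C12 is set by axial-to-central chirality transfer: the C5–C6 vinyl group on C7 lies on one face of the pentadienyl plane, C8 bonds through its opposite lobe, and this fixes the sense of conrotation (R at C12 with the ketone oxygen outside) while swinging the chain toward C9, which gives the 7Z alkene kinetically. The step needs monocoupling of the CBr2 group, C–C closure in preference to oxa-6π closure to a 2-alkylidene-2H-pyran or protonation of the allene, and no migration of the C14 alkene; these should be secured by the two equivalent bromines on C10 (either coupling site and either alkene geometry funnels to 23), by the donor oxygen on C9 (it makes C8 the nucleophilic terminus and the product cation an oxocarbenium ion), by the allene (no inside substituent at C8, strain release) and by an aprotic, mild Lewis acid bound to the carbonyl oxygen at or below 0 °C.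

**Compound list**

1 | (Z)-non-3-en-1-ol | CCCCC/C=C\CCO | starting material
2 | (Z)-non-3-enal | CCCCC/C=C\CC=O | intermediate
3 | ethynylmagnesium bromide | C#C[Mg]Br | starting material
4 | (5Z)-undec-5-en-1-yn-3-ol (racemic) | CCCCC/C=C\CC(O)C#C | intermediate
5 | (5Z)-1-bromoundec-5-en-1-yn-3-ol (racemic) | CCCCC/C=C\CC(O)C#CBr | intermediate
6 | (5Z)-1-bromoundec-5-en-1-yn-3-one | CCCCC/C=C\CC(=O)C#CBr | intermediate
7 | (5Z)-1,1-dibromoundeca-1,5-dien-3-one | CCCCC/C=C\CC(=O)C=C(Br)Br | intermediate
8 | 4-bromo-1,1,1-trimethoxybutane (trimethyl 4-bromoorthobutyrate) | COC(OC)(OC)CCCBr | starting material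
9 | lithium acetylide–ethylenediamine complex | [Li]C#C.NCCN | starting material
10 | 6,6,6-trimethoxyhex-1-yne | COC(OC)(OC)CCCC#C | intermediate
11 | [(1E)-6,6,6-trimethoxyhex-1-en-1-yl]zirconocene chloride (not isolated) | COC(OC)(OC)CCC/C=C/[Zr](Cl)(C1C=CC=C1)C1C=CC=C1 | intermediate
12 | (1E)-1-iodo-6,6,6-trimethoxyhex-1-ene | COC(OC)(OC)CCC/C=C/I | intermediate
13 | 3,3-diethoxyprop-1-yne | CCOC(OCC)C#C | starting material
14 | threo-butane-2,3-diol (one enantiomer; its two centres are written without stereodescriptors in the SMILES of 14, 15 and 18–24) | CC(O)C(C)O | starting material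
15 | 2-ethynyl-trans-4,5-dimethyl-1,3-dioxolane | C#CC1OC(C)C(C)O1 | intermediate
16 | [(1E)-6,6,6-trimethoxyhex-1-en-1-yl]lithium (not isolated) | COC(OC)(OC)CCC/C=C/[Li] | intermediate
17 | [(1E)-6,6,6-trimethoxyhex-1-en-1-yl]copper, as its MgBr2 complex (not isolated) | COC(OC)(OC)CCC/C=C/[Cu] | intermediate
18 | threo-3-{[(aR,4E)-9,9,9-trimethoxynona-1,2,4-trien-1-yl]oxy}butan-2-ol | CC(O)C(C)OC([H])=[C@]=C([H])/C=C/CCCC(OC)(OC)OC | intermediate
19 | tert-butyl(dimethyl){[threo-3-{[(aR,4E)-9,9,9-trimethoxynona-1,2,4-trien-1-yl]oxy}butan-2-yl]oxy}silane | CC(O[Si](C)(C)C(C)(C)C)C(C)OC([H])=[C@]=C([H])/C=C/CCCC(OC)(OC)OC | intermediate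
20 | 1-lithio derivative of 19, lithium on the oxygen-bearing allene carbon, axis retained (not isolated) | CC(O[Si](C)(C)C(C)(C)C)C(C)OC([Li])=[C@]=C([H])/C=C/CCCC(OC)(OC)OC | intermediate
21 | tributyl[(aS,4E)-1-{[threo-3-{[tert-butyl(dimethyl)silyl]oxy}butan-2-yl]oxy}-9,9,9-trimethoxynona-1,2,4-trien-1-yl]stannane | CC(O[Si](C)(C)C(C)(C)C)C(C)OC([Sn](CCCC)(CCCC)CCCC)=[C@]=C([H])/C=C/CCCC(OC)(OC)OC | intermediate
22 | (5E,10Z,14Z,aR)-10-bromo-9-{[threo-3-{[tert-butyl(dimethyl)silyl]oxy}butan-2-yl]oxy}-1,1,1-trimethoxyicosa-5,7,8,10,14-pentaen-12-one, C9 trans to C12 across C10=C11 (not isolated) | CCCCC/C=C\CC(=O)/C=C(Br)/C(OC(C)C(C)O[Si](C)(C)C(C)(C)C)=[C@@]=C([H])/C=C/CCCC(OC)(OC)OC | intermediate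
23 | (10E)-isomer of 22, C9 cis to C12 across C10=C11 (not isolated) | CCCCC/C=C\CC(=O)/C=C(Br)\C(OC(C)C(C)O[Si](C)(C)C(C)(C)C)=[C@@]=C([H])/C=C/CCCC(OC)(OC)OC | intermediate
24 | cyclised C9 O-alkyl oxocarbenium bromide with C12 bromomagnesium alkoxide, orthoester intact (not isolated) | CCCCC/C=C\C[C@@]1(O[Mg]Br)C=C(Br)C(=[O+]C(C)C(C)O[Si](C)(C)C(C)(C)C)/C1=C\C=C\CCCC(OC)(OC)OC.[Br-] | intermediate
25 | methyl (5E,7Z,12R,14Z)-10-bromo-12-hydroxy-9-oxoprosta-5,7,10,14-tetraenoate | CCCCC/C=C\C[C@@]1(O)C=C(Br)C(=O)/C1=C\C=C\CCCC(=O)OC | target

**Summary**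

Total step count: 12. Longest linear sequence: 6 steps (steps 1–5 then 12, or steps 6, 7, 9, 10, 11 then 12).

**Steps most likely to fail**

Step 12 (proposed new method). What may go wrong: incomplete equilibration of the C10=C11 geometry, diversion of the cis isomer into oxa-6π closure or allene protonation, or erosion of the allene axis before ring closure. The fallback uses known chemistry, sets out from 7 and returns at 25. Stille coupling of 7 with tributyl(1-ethoxyvinyl)stannane (Pd(PPh3)4, toluene, 80 °C) should give the bromo dienyl ether F1. N-Bromosuccinimide in aqueous THF at 0 °C should convert its enol ether into the bromomethyl ketone F2. CrCl2 in THF, with LiBr to equilibrate the geometry of the β-bromo enone, should close the ring by an intramolecular Reformatsky-type aldol addition to the racemic hydroxycyclopentenone F3. The (S)-enantiomer F4 is then taken by chromatography on a chiral stationary phase. The dianion of F4 (LiN(iPr)2, 2.2 equiv, THF, −78 °C) is added to methyl (E)-7-oxohept-5-enoate F5 (from methyl hex-5-enoate and crotonaldehyde by cross-metathesis with the second-generation Grubbs catalyst) to give the aldol F6. MsCl/Et3N should dehydrate F6 to 25 and its 7E isomer F7, which are separated. This gives up synthetic control of C12 and of the exocyclic alkene geometry.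

Step 9. What may go wrong: deprotonation of the terminal alkyne instead of carbocupration, sluggish addition of the alkenylcopper, or low facial selectivity in the β-alkoxide elimination, which would lower the enantiomeric purity of everything downstream. The fallback sets out from 12 and (2R,3R)-butane-2,3-diol F13 and returns at step 11, with F14 in place of 19. Monoalkylation of F13 (NaH, propargyl bromide, THF) should give the propargyl ether F8. Sonogashira coupling of F8 with 12 (PdCl2(PPh3)2, CuI, Et3N) should give the enyne F9, and TBSCl/imidazole its silyl ether F10. KOtBu (catalytic, THF) should isomerise the propargyl ether to the allenyl ether as a mixture of F14 and its axial epimer F11; these are diastereomers and are separated by preparative HPLC.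

Step 7. What may go wrong: cleavage of the orthoester by Lewis-acidic zirconium and iodine species during iodinolysis, which would expose an ester to t-BuLi in step 9. The fallback sets out from 10 and returns at 12. Hydroboration of 10 with pinacolborane (dicyclohexylborane, 5 mol%, neat, rt) should give the (E)-alkenylboronate F12, and iododeboronation under basic conditions (aq. NaOH, I2, THF, 0 °C) should give 12 with retention.

**Further compounds**

F1 | step 12 | (5Z)-1-bromo-1-(1-ethoxyvinyl)... bromo dienyl ether: (7Z)-3-bromo-2-ethoxytrideca-1,3,7-trien-5-one | CCCCC/C=C\CC(=O)C=C(Br)C(=C)OCC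
F2 | step 12 | (7Z)-1,3-dibromotrideca-3,7-diene-2,5-dione | CCCCC/C=C\CC(=O)C=C(Br)C(=O)CBr
F3 | step 12 | racemic 2-bromo-4-hydroxy-4-[(2Z)-oct-2-en-1-yl]cyclopent-2-en-1-one | CCCCC/C=C\CC1(O)C=C(Br)C(=O)C1
F4 | step 12 | (4S)-2-bromo-4-hydroxy-4-[(2Z)-oct-2-en-1-yl]cyclopent-2-en-1-one | CCCCC/C=C\C[C@@]1(O)C=C(Br)C(=O)C1
F5 | step 12 | methyl (E)-7-oxohept-5-enoate | COC(=O)CCC/C=C/C=O
F6 | step 12 | aldol adduct of F4 and F5 (mixture at the two new centres) | CCCCC/C=C\C[C@@]1(O)C=C(Br)C(=O)C1C(O)/C=C/CCCC(=O)OC
F7 | step 12 | methyl (5E,7E,12R,14Z)-10-bromo-12-hydroxy-9-oxoprosta-5,7,10,14-tetraenoate | CCCCC/C=C\C[C@@]1(O)C=C(Br)C(=O)/C1=C/C=C/CCCC(=O)OC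
F8 | step 9 | (2R,3R)-3-(prop-2-yn-1-yloxy)butan-2-ol | C[C@@H](O)[C@@H](C)OCC#C
F9 | step 9 | (2R,3R)-3-{[(4E)-9,9,9-trimethoxynon-4-en-2-yn-1-yl]oxy}butan-2-ol | C[C@@H](O)[C@@H](C)OCC#C/C=C/CCCC(OC)(OC)OC
F10 | step 9 | tert-butyldimethylsilyl ether of F9 | C[C@@H](O[Si](C)(C)C(C)(C)C)[C@@H](C)OCC#C/C=C/CCCC(OC)(OC)OC
F11 | step 9 | (aS)-epimer of F14 | C[C@@H](O[Si](C)(C)C(C)(C)C)[C@@H](C)OC([H])=[C@@]=C([H])/C=C/CCCC(OC)(OC)OC
F12 | step 7 | 4,4,5,5-tetramethyl-2-[(1E)-6,6,6-trimethoxyhex-1-en-1-yl]-1,3,2-dioxaborolane | COC(OC)(OC)CCC/C=C/B1OC(C)(C)C(C)(C)O1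
F13 | step 9 | (2R,3R)-butane-2,3-diol | C[C@@H](O)[C@@H](C)O
F14 | step 9 | tert-butyl(dimethyl){[(2R,3R)-3-{[(aR,4E)-9,9,9-trimethoxynona-1,2,4-trien-1-yl]oxy}butan-2-yl]oxy}silane (from F10, separated by HPLC) | C[C@@H](O[Si](C)(C)C(C)(C)C)[C@@H](C)OC([H])=[C@]=C([H])/C=C/CCCC(OC)(OC)OC
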